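**Retrosynthetic overview**

1. Target 15 ⇐ its 7,4′-bis(triisopropylsilyl) ether 14 (fluoride, last step). Rings A and B are bought as 2,4,6-trihydroxyacetophenone 1 and vanillin 5; ring C is the only ring built and it is closed last.
2. Ring C ⇐ C2–C3 bond, by a visible-light Norrish–Yang cyclisation of the achiral ortho-(benzyloxy)aryl glyoxal 11. The glyoxal is stored as its lactol 12 (a temporary five-membered ring that the catalyst opens). One step makes the ring, both stereocentres and the free 3-OH.
3. Enabling features: the C2–H bond is benzylic to ring B and α to O1, and lies across ring A within reach of the aldehyde oxygen O3 (1,7-relationship). The 5-OH beside the C4 ketone gives an O5/O4 two-point site for a chiral scandium Lewis acid, which unmasks the chromophore and shields one face of C3.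
4. 12 ⇐ methyl ketone 8 (diazo transfer, then oxygen-atom transfer). 8 ⇐ 1 by C-prenylation, 4-O-silylation and Mitsunobu etherification of the 6-OH with the silylated vanillyl alcohol 7 (from 5).

Key step: step 8

Assumption: the ortho-hydroxyaryl glyoxal 11 is taken to rest as its cyclic hemiacetal 12, as ortho-hydroxyaryl 1,2-dicarbonyl compounds normally do. The two are ring–chain tautomers, so the catalyst-bound open form that reacts in step 8 is compound 11 again, held on scandium, and not a new compound.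

Assumption: the sense of induction of the scandium–PyBox complex cannot be predicted with certainty; the enantiomer of the ligand, 2,6-bis(4-tert-butyl-4,5-dihydro-1,3-oxazol-2-yl)pyridine, is chosen so that (2R,3R)-14 is formed.

**Route**

Step 1
Reactants: 1 2,4,6-trihydroxyacetophenone; 2 prenyl bromide (1-bromo-3-methylbut-2-ene)
Product: 3 1-[2,4,6-trihydroxy-3-(3-methylbut-2-en-1-yl)phenyl]ethan-1-one
Conditions: DBU (1.0 equiv), THF, 0 °C to rt
Reagents that add atoms: none
Why: C-alkylation of the ambident phloroglucinol-type phenoxide (Friedel–Crafts-type C-prenylation); the two free ring positions of 1 are equivalent, so only one mono-C-prenyl isomer can form.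

Step 2
Reactants: 3 1-[2,4,6-trihydroxy-3-(3-methylbut-2-en-1-yl)phenyl]ethan-1-one
Product: 4 1-[2,6-dihydroxy-3-(3-methylbut-2-en-1-yl)-4-(triisopropylsilyloxy)phenyl]ethan-1-one
Conditions: TIPSCl (1.05 equiv), imidazole, DMF, 0 °C
Reagents that add atoms: triisopropylsilyl chloride, CC(C)[Si](Cl)(C(C)C)C(C)C
Why: Silyl ether formation should take place at the 4-OH, the most acidic hydroxyl (para to the acetyl group) and the one that neither hydrogen-bonds to the carbonyl oxygen nor sits beside the acetyl group.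

Step 3
Reactants: 5 vanillin (4-hydroxy-3-methoxybenzaldehyde)
Product: 6 3-methoxy-4-(triisopropylsilyloxy)benzaldehyde
Conditions: TIPSCl (1.1 equiv), imidazole, DMF, rt
Reagents that add atoms: triisopropylsilyl chloride, CC(C)[Si](Cl)(C(C)C)C(C)C
Why: Silyl ether formation on the only phenol of vanillin.

Step 4
Reactants: 6 3-methoxy-4-(triisopropylsilyloxy)benzaldehyde
Product: 7 [3-methoxy-4-(triisopropylsilyloxy)phenyl]methanol
Conditions: NaBH4, MeOH, 0 °C
Reagents that add atoms: none
Why: Hydride reduction of the aldehyde to the benzylic alcohol; the aryl silyl ether is not touched.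

Step 5
Reactants: 4 1-[2,6-dihydroxy-3-(3-methylbut-2-en-1-yl)-4-(triisopropylsilyloxy)phenyl]ethan-1-one; 7 [3-methoxy-4-(triisopropylsilyloxy)phenyl]methanol
Product: 8 1-[2-hydroxy-6-{[3-methoxy-4-(triisopropylsilyloxy)phenyl]methoxy}-3-(3-methylbut-2-en-1-yl)-4-(triisopropylsilyloxy)phenyl]ethan-1-one
Conditions: PPh3 (1.2 equiv), DIAD (1.2 equiv), THF, 0 °C to rt
Reagents that add atoms: none
Why: Mitsunobu etherification of a phenol with a primary benzylic alcohol; the 6-OH, flanked only by H-5, should react in preference to the 2-OH, which is flanked by the prenyl group and held in the hydrogen bond to the ketone.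

Step 6
Reactants: 8 1-[2-hydroxy-6-{[3-methoxy-4-(triisopropylsilyloxy)phenyl]methoxy}-3-(3-methylbut-2-en-1-yl)-4-(triisopropylsilyloxy)phenyl]ethan-1-one
Product: 10 2-diazo-1-[2-hydroxy-6-{[3-methoxy-4-(triisopropylsilyloxy)phenyl]methoxy}-3-(3-methylbut-2-en-1-yl)-4-(triisopropylsilyloxy)phenyl]ethan-1-one, via trifluoroacetyl ketone 9 (not isolated)
Conditions: LiN(SiMe3)2 (2.2 equiv), THF, −78 °C; CF3CO2CH2CF3 (1.3 equiv); aq. HCl; then MsN3 (1.5 equiv), Et3N (1.5 equiv), H2O (1 equiv), MeCN, rt
Reagents that add atoms: 2,2,2-trifluoroethyl trifluoroacetate, O=C(OCC(F)(F)F)C(F)(F)F (its acyl group is held only by 9); methanesulfonyl azide, CS(=O)(=O)N=[N+]=[N-]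
Why: Detrifluoroacetylative diazo transfer (Claisen trifluoroacetylation of the ketone enolate, then Regitz-type diazo transfer with loss of the activating acyl group); the second equivalent of base covers the phenol, which is returned on work-up.

Step 7
Reactants: 10 2-diazo-1-[2-hydroxy-6-{[3-methoxy-4-(triisopropylsilyloxy)phenyl]methoxy}-3-(3-methylbut-2-en-1-yl)-4-(triisopropylsilyloxy)phenyl]ethan-1-one
Product: 12 2-hydroxy-4-{[3-methoxy-4-(triisopropylsilyloxy)phenyl]methoxy}-7-(3-methylbut-2-en-1-yl)-6-(triisopropylsilyloxy)-1-benzofuran-3(2H)-one, via open-chain aryl glyoxal 11 (not isolated)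
Conditions: dimethyldioxirane (1.0 equiv, acetone), CH2Cl2, −78 to −30 °C; evaporate
Reagents that add atoms: dimethyldioxirane, CC1(C)OO1
Why: Oxygen-atom transfer from the dioxirane to the nucleophilic diazo carbon with loss of N2 (dioxirane oxidation of an α-diazoketone to an α-ketoaldehyde) should be much faster than epoxidation of the prenyl alkene; the 5-OH then adds to the new aldehyde to give the lactol as a mixture of epimers, which is of no consequence.

Step 8
Reactants: 12 2-hydroxy-4-{[3-methoxy-4-(triisopropylsilyloxy)phenyl]methoxy}-7-(3-methylbut-2-en-1-yl)-6-(triisopropylsilyloxy)-1-benzofuran-3(2H)-one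
Product: 14 (2R,3R)-3,5-dihydroxy-2-[3-methoxy-4-(triisopropylsilyloxy)phenyl]-6-(3-methylbut-2-en-1-yl)-7-(triisopropylsilyloxy)-2,3-dihydro-4H-chromen-4-one, via triplet 1,6-biradical 13 (not isolated)
Conditions: Sc(OTf)3 (20 mol %), the appropriate enantiomer of tBu-PyBox (24 mol %), 2,6-di-tert-butylpyridine (20 mol %), 4 Å MS, degassed MeCN/PhCF3 (1:3, 2 mM), 450 nm LED, −20 °C; aq. NaHCO3 work-up
Reagents that add atoms: none
Why: Proposed new method: the chiral scandium–PyBox Lewis acid should bind lactol 12 through the phenol oxygen O5 and the ketone oxygen O4 and hold it as its yellow ring–chain tautomer, the open 1,2-dicarbonyl form 11 first met in step 7, with the aldehyde oxygen O3 left free, so that excitation of the n,π* band gives a triplet in which O3 abstracts the C2–H atom (benzylic to ring B, α to O1) through an eight-membered transition state (1,7-hydrogen atom transfer), and the 1,6-biradical 13 then joins C2 to C3 after intersystem crossing. The closest known reaction types are the Norrish–Yang cyclisation of 1-(ortho-alkylaryl)-1,2-diones to 2-hydroxyindan-1-ones, in which the remote carbonyl oxygen likewise abstracts, and the scandium–PyBox-controlled triplet [2+2] cycloadditions of 2′-hydroxychalcones, which rely on the same two-point binding of an ortho-hydroxyaryl ketone. Ring C, the only ring closed, forms by recombination of the two radical centres of 13 in a six-membered, chair-like arrangement. C3 is set by the ligand, because the chelated C3 radical is coplanar with ring A and one of its faces is covered by a tert-butyl-oxazoline arm, so that C2 should add to the open face; C2 is set relative to C3 by the chair-like closure that keeps ring B pseudo-equatorial and the C3–OH hydrogen-bonded to O4, which gives the 2,3-trans arrangement. The step needs abstraction by O3 and not by O4 (which would lead to a dihydrobenzofuranol), secured because O4 is tied to scandium and the anti arrangement of the two carbonyl groups places O3 next to the O1–CH2 group; it needs no racemic background reaction, secured because unbound 12 is a colourless lactol that does not absorb at 450 nm; and it needs the prenyl alkene and the silyl ethers to stay intact, which the low temperature, the buffered Lewis acid and the lack of a reachable C–H bond on these groups should allow.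

Step 9
Reactants: 14 (2R,3R)-3,5-dihydroxy-2-[3-methoxy-4-(triisopropylsilyloxy)phenyl]-6-(3-methylbut-2-en-1-yl)-7-(triisopropylsilyloxy)-2,3-dihydro-4H-chromen-4-one
Product: 15 (2R,3R)-3,5,7-trihydroxy-2-(4-hydroxy-3-methoxyphenyl)-6-(3-methylbut-2-en-1-yl)-2,3-dihydro-4H-chromen-4-one
Conditions: Bu4NF (2.4 equiv), AcOH (2.6 equiv), THF, 0 °C
Reagents that add atoms: none
Why: Fluoride cleavage of the two aryl silyl ethers; the acetic acid buffer keeps the 4′-phenol protonated, so the C2–O1 bond should not open through a quinone methide and neither stereocentre should be epimerised.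

**Compound list**

1 | 2,4,6-trihydroxyacetophenone | CC(=O)c1c(O)cc(O)cc1O | starting material
2 | prenyl bromide (1-bromo-3-methylbut-2-ene) | CC(C)=CCBr | starting material
3 | 1-[2,4,6-trihydroxy-3-(3-methylbut-2-en-1-yl)phenyl]ethan-1-one | CC(=O)c1c(O)cc(O)c(CC=C(C)C)c1O | intermediate
4 | 1-[2,6-dihydroxy-3-(3-methylbut-2-en-1-yl)-4-(triisopropylsilyloxy)phenyl]ethan-1-one | CC(=O)c1c(O)cc(O[Si](C(C)C)(C(C)C)C(C)C)c(CC=C(C)C)c1O | intermediate
5 | vanillin | COc1cc(C=O)ccc1O | starting material
6 | 3-methoxy-4-(triisopropylsilyloxy)benzaldehyde | COc1cc(C=O)ccc1O[Si](C(C)C)(C(C)C)C(C)C | intermediate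
7 | [3-methoxy-4-(triisopropylsilyloxy)phenyl]methanol | COc1cc(CO)ccc1O[Si](C(C)C)(C(C)C)C(C)C | intermediate
8 | 1-[2-hydroxy-6-{[3-methoxy-4-(triisopropylsilyloxy)phenyl]methoxy}-3-(3-methylbut-2-en-1-yl)-4-(triisopropylsilyloxy)phenyl]ethan-1-one | CC(=O)c1c(OCc2ccc(O[Si](C(C)C)(C(C)C)C(C)C)c(OC)c2)cc(O[Si](C(C)C)(C(C)C)C(C)C)c(CC=C(C)C)c1O | intermediate
9 | 4,4,4-trifluoro-1-[2-hydroxy-6-{[3-methoxy-4-(triisopropylsilyloxy)phenyl]methoxy}-3-(3-methylbut-2-en-1-yl)-4-(triisopropylsilyloxy)phenyl]butane-1,3-dione | O=C(CC(=O)C(F)(F)F)c1c(OCc2ccc(O[Si](C(C)C)(C(C)C)C(C)C)c(OC)c2)cc(O[Si](C(C)C)(C(C)C)C(C)C)c(CC=C(C)C)c1O | intermediate (not isolated)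
10 | 2-diazo-1-[2-hydroxy-6-{[3-methoxy-4-(triisopropylsilyloxy)phenyl]methoxy}-3-(3-methylbut-2-en-1-yl)-4-(triisopropylsilyloxy)phenyl]ethan-1-one | [N-]=[N+]=CC(=O)c1c(OCc2ccc(O[Si](C(C)C)(C(C)C)C(C)C)c(OC)c2)cc(O[Si](C(C)C)(C(C)C)C(C)C)c(CC=C(C)C)c1O | intermediate
11 | 2-[2-hydroxy-6-{[3-methoxy-4-(triisopropylsilyloxy)phenyl]methoxy}-3-(3-methylbut-2-en-1-yl)-4-(triisopropylsilyloxy)phenyl]-2-oxoacetaldehyde (open-chain aryl glyoxal, the ring–chain tautomer of 12) | O=CC(=O)c1c(OCc2ccc(O[Si](C(C)C)(C(C)C)C(C)C)c(OC)c2)cc(O[Si](C(C)C)(C(C)C)C(C)C)c(CC=C(C)C)c1O | intermediate (not isolated)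
12 | 2-hydroxy-4-{[3-methoxy-4-(triisopropylsilyloxy)phenyl]methoxy}-7-(3-methylbut-2-en-1-yl)-6-(triisopropylsilyloxy)-1-benzofuran-3(2H)-one (lactol, both epimers at the lactol carbon) | OC1Oc2c(CC=C(C)C)c(O[Si](C(C)C)(C(C)C)C(C)C)cc(OCc3ccc(O[Si](C(C)C)(C(C)C)C(C)C)c(OC)c3)c2C1=O | intermediate
13 | triplet 1,6-biradical formed from the catalyst-bound open-chain tautomer of 12 after hydrogen transfer from the O–CH2 group to the aldehyde oxygen (radical centres at the future C2 and C3, written without the metal) | O[CH]C(=O)c1c(O[CH]c2ccc(O[Si](C(C)C)(C(C)C)C(C)C)c(OC)c2)cc(O[Si](C(C)C)(C(C)C)C(C)C)c(CC=C(C)C)c1O | intermediate (not isolated)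
14 | (2R,3R)-3,5-dihydroxy-2-[3-methoxy-4-(triisopropylsilyloxy)phenyl]-6-(3-methylbut-2-en-1-yl)-7-(triisopropylsilyloxy)-2,3-dihydro-4H-chromen-4-one | COc1cc([C@H]2Oc3cc(O[Si](C(C)C)(C(C)C)C(C)C)c(CC=C(C)C)c(O)c3C(=O)[C@@H]2O)ccc1O[Si](C(C)C)(C(C)C)C(C)C | intermediate
15 | (2R,3R)-3,5,7-trihydroxy-2-(4-hydroxy-3-methoxyphenyl)-6-(3-methylbut-2-en-1-yl)-2,3-dihydro-4H-chromen-4-one | COc1cc([C@H]2Oc3cc(O)c(CC=C(C)C)c(O)c3C(=O)[C@@H]2O)ccc1O | target

Total step count: 9. Longest linear sequence: 7 steps (steps 1, 2, 5, 6, 7, 8, 9 from 1; the branch from 5 through steps 3 and 4 is equally long).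

**Steps most likely to fail**

1. Step 8 (bears the label "Proposed new method:"). The hydrogen atom may be abstracted through the ketone oxygen, with closure to a five-membered ring; the lactol may not open on the catalyst; the facial control may be poor; or the Lewis acid may add the 5-OH to the prenyl double bond.

   The fallback uses known chemistry, sets out from diazoketone 10 and comes back to the route at target 15. The 5-OH of 10 would be silylated (TBSCl, imidazole, DMF) to give 2-diazo-1-[2-(tert-butyldimethylsilyloxy)-6-{[3-methoxy-4-(triisopropylsilyloxy)phenyl]methoxy}-3-(3-methylbut-2-en-1-yl)-4-(triisopropylsilyloxy)phenyl]ethan-1-one F1. Decomposition of F1 with Rh2(PTTL)4, dirhodium tetrakis(N-phthaloyl-tert-leucinate) (1 mol %, CH2Cl2, −20 °C; the catalyst antipode is chosen to suit), should insert the carbenoid carbon into the benzylic C–H bond next to O1. This is a reaction type known for ortho-alkoxyaryl α-diazoketones with chiral dirhodium carboxylates, and it would give the (2S)-5-(tert-butyldimethylsilyloxy)-7-(triisopropylsilyloxy)-6-prenylflavanone F2. Soft enolisation (Me3SiOTf, Et3N, CH2Cl2, 0 °C) would give the 4-(trimethylsilyloxy)-2H-chromene F3. Rubottom oxidation (dimethyldioxirane, acetone, −78 °C, then dilute aqueous citric acid) should deliver the oxygen to the face away from ring B and give the (2R,3R)-5-(tert-butyldimethylsilyloxy)-3-hydroxyflavanone F4. Desilylation of F4 under the conditions of step 9, with more fluoride, would give 15.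

2. Step 7. The dioxirane may epoxidise the prenyl double bond or oxidise the electron-rich rings before, or along with, the diazo carbon.

   The fallback sets out from ketone 8 and comes back to the route at lactol 12; it also replaces step 6. The dianion of 8 (KN(SiMe3)2, 2.2 equiv, THF, −78 °C) would be hydroxylated with 2-(phenylsulfonyl)-3-phenyloxaziridine to give 2-hydroxy-1-[2-hydroxy-6-{[3-methoxy-4-(triisopropylsilyloxy)phenyl]methoxy}-3-(3-methylbut-2-en-1-yl)-4-(triisopropylsilyloxy)phenyl]ethan-1-one F5. Oxidation of its primary alcohol with Dess–Martin periodinane (NaHCO3, CH2Cl2, 0 °C) would give the glyoxal, which closes to 12. Neither reagent attacks an isolated trisubstituted alkene.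

3. Step 5. The etherification may take place at the wrong ortho hydroxyl, or the activated benzylic alcohol may alkylate the electron-rich ring A at carbon.

   The fallback sets out from 1 and comes back to the route at 8; it replaces steps 1, 2 and 5 and fixes the regiochemistry by construction. Silylation of the 4-OH of 1 (TIPSCl, imidazole, DMF) would give 1-[2,6-dihydroxy-4-(triisopropylsilyloxy)phenyl]ethan-1-one F6. Mitsunobu etherification of one of its two equivalent ortho hydroxyls with 7 (PPh3, DIAD, THF) would give 1-[2-hydroxy-6-{[3-methoxy-4-(triisopropylsilyloxy)phenyl]methoxy}-4-(triisopropylsilyloxy)phenyl]ethan-1-one F7. Allylic etherification of the remaining hydroxyl with tert-butyl 2-methylbut-3-en-2-yl carbonate and Pd(PPh3)4 (zerovalent palladium, THF) would give the 1,1-dimethylallyl ether 1-[2-{[3-methoxy-4-(triisopropylsilyloxy)phenyl]methoxy}-6-[(2-methylbut-3-en-2-yl)oxy]-4-(triisopropylsilyloxy)phenyl]ethan-1-one F8. Aromatic Claisen rearrangement of F8 (Eu(fod)3 cat., CHCl3, 50 °C) moves the allyl unit, with allylic transposition, to the only free ortho carbon and gives 8.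

**Further compounds**

F1 | step 8 | 2-diazo-1-[2-(tert-butyldimethylsilyloxy)-6-{[3-methoxy-4-(triisopropylsilyloxy)phenyl]methoxy}-3-(3-methylbut-2-en-1-yl)-4-(triisopropylsilyloxy)phenyl]ethan-1-one | [N-]=[N+]=CC(=O)c1c(OCc2ccc(O[Si](C(C)C)(C(C)C)C(C)C)c(OC)c2)cc(O[Si](C(C)C)(C(C)C)C(C)C)c(CC=C(C)C)c1O[Si](C)(C)C(C)(C)C
F2 | step 8 | (2S)-5-(tert-butyldimethylsilyloxy)-2-[3-methoxy-4-(triisopropylsilyloxy)phenyl]-6-(3-methylbut-2-en-1-yl)-7-(triisopropylsilyloxy)-2,3-dihydro-4H-chromen-4-one | COc1cc([C@H]2Oc3cc(O[Si](C(C)C)(C(C)C)C(C)C)c(CC=C(C)C)c(O[Si](C)(C)C(C)(C)C)c3C(=O)C2)ccc1O[Si](C(C)C)(C(C)C)C(C)C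
F3 | step 8 | (2S)-5-(tert-butyldimethylsilyloxy)-2-[3-methoxy-4-(triisopropylsilyloxy)phenyl]-6-(3-methylbut-2-en-1-yl)-7-(triisopropylsilyloxy)-4-(trimethylsilyloxy)-2H-chromene | COc1cc([C@H]2Oc3cc(O[Si](C(C)C)(C(C)C)C(C)C)c(CC=C(C)C)c(O[Si](C)(C)C(C)(C)C)c3C(O[Si](C)(C)C)=C2)ccc1O[Si](C(C)C)(C(C)C)C(C)C
F4 | step 8 | (2R,3R)-5-(tert-butyldimethylsilyloxy)-3-hydroxy-2-[3-methoxy-4-(triisopropylsilyloxy)phenyl]-6-(3-methylbut-2-en-1-yl)-7-(triisopropylsilyloxy)-2,3-dihydro-4H-chromen-4-one | COc1cc([C@H]2Oc3cc(O[Si](C(C)C)(C(C)C)C(C)C)c(CC=C(C)C)c(O[Si](C)(C)C(C)(C)C)c3C(=O)[C@@H]2O)ccc1O[Si](C(C)C)(C(C)C)C(C)C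
F5 | step 7 | 2-hydroxy-1-[2-hydroxy-6-{[3-methoxy-4-(triisopropylsilyloxy)phenyl]methoxy}-3-(3-methylbut-2-en-1-yl)-4-(triisopropylsilyloxy)phenyl]ethan-1-one | OCC(=O)c1c(OCc2ccc(O[Si](C(C)C)(C(C)C)C(C)C)c(OC)c2)cc(O[Si](C(C)C)(C(C)C)C(C)C)c(CC=C(C)C)c1O
F6 | step 5 | 1-[2,6-dihydroxy-4-(triisopropylsilyloxy)phenyl]ethan-1-one | CC(=O)c1c(O)cc(O[Si](C(C)C)(C(C)C)C(C)C)cc1O
F7 | step 5 | 1-[2-hydroxy-6-{[3-methoxy-4-(triisopropylsilyloxy)phenyl]methoxy}-4-(triisopropylsilyloxy)phenyl]ethan-1-one | CC(=O)c1c(OCc2ccc(O[Si](C(C)C)(C(C)C)C(C)C)c(OC)c2)cc(O[Si](C(C)C)(C(C)C)C(C)C)cc1O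
F8 | step 5 | 1-[2-{[3-methoxy-4-(triisopropylsilyloxy)phenyl]methoxy}-6-[(2-methylbut-3-en-2-yl)oxy]-4-(triisopropylsilyloxy)phenyl]ethan-1-one | CC(=O)c1c(OCc2ccc(O[Si](C(C)C)(C(C)C)C(C)C)c(OC)c2)cc(O[Si](C(C)C)(C(C)C)C(C)C)cc1OC(C)(C)C=C
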